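**Strategy.** The target is C2-symmetric: two 3,5-dihydroxyphenyl rings are joined by a tetradecane chain whose central C7–C8 bond lies on the symmetry element and links two unfunctionalised methylenes of identical polarity. The route rests on cutting that bond into two identical 7-arylheptyl halves. The key step is a nickel-catalysed reductive homocoupling of a primary alkyl bromide. It joins the two electrophilic carbons directly and should deliver the complete C14-linked bis-arene skeleton in one operation, leaving no activating group to remove. Its precursor, 1-(7-bromoheptyl)-3,5-dimethoxybenzene, comes in one step from 1-bromo-3,5-dimethoxybenzene and 1,7-dibromoheptane. Fourfold O-demethylation completes the route.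

Key step: step 2

Remark: the target has no stereocentre and no stereogenic double bond, so no stereocontrol is required; the phenols are carried as methyl ethers until the last step.

**Step 1**
Reactants: 1 1-bromo-3,5-dimethoxybenzene; 2 1,7-dibromoheptane
Product: 4 1-(7-bromoheptyl)-3,5-dimethoxybenzene, via (3,5-dimethoxyphenyl)magnesium bromide 3 (not isolated)
Conditions: Mg, THF, reflux; then slow addition to 2 (4 equiv), Li2CuCl4 (3 mol %), THF, 0 °C → rt
Reagents that add atoms: none
Why: Magnesium insertion gives the aryl Grignard reagent, which should undergo copper-catalysed (Kochi-type) sp2–sp3 cross-coupling with a primary alkyl bromide; the fourfold excess of dibromide and inverse addition should hold the reaction at mono-substitution, and excess 2 is recovered by distillation.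

**Step 2**
Reactants: 4 1-(7-bromoheptyl)-3,5-dimethoxybenzene (two molecules)
Product: 5 1,14-bis(3,5-dimethoxyphenyl)tetradecane
Conditions: NiCl2·glyme (5 mol %), 4,4′,4″-tri-tert-butyl-2,2′:6′,2″-terpyridine (5 mol %), Mn powder (1 equiv), DMF, 40 °C
Reagents that add atoms: none
Why: Mn reduces the Ni(II)–terpyridine precatalyst to a low-valent nickel species that abstracts bromine from 4 to give a primary alkyl radical and then an alkylnickel; activation of a second molecule of 4 gives a dialkylnickel(III) species, whose reductive elimination forms the central C(sp3)–C(sp3) bond while Mn returns nickel to its low-valent state. The closest known reaction type is the nickel-catalysed reductive (Wurtz-type) homocoupling of unactivated primary alkyl halides with manganese as terminal reductant. No ring is closed and no stereocentre is created. The step needs C–C coupling to outrun β-hydride elimination and hydrodehalogenation; the tridentate terpyridine ligand blocks the cis coordination site that β-hydride elimination requires, and the bromide is primary and unhindered. Because the two partners are identical, no cross-selectivity question arises and only one coupling product is possible. The aryl methyl ethers and the arene rings should be inert to low-valent nickel at 40 °C.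

**Step 3**
Reactants: 5 1,14-bis(3,5-dimethoxyphenyl)tetradecane
Product: 6 bisnorstriatol, 5,5′-(tetradecane-1,14-diyl)bis(benzene-1,3-diol)
Conditions: BBr3 (6 equiv), CH2Cl2, −78 °C → rt; then H2O
Reagents that add atoms: none
Why: Lewis-acid ether cleavage with BBr3 (boron complexation at oxygen, bromide SN2 attack at methyl) should release all four phenols on hydrolytic work-up; the saturated chain and the arenes carry nothing else that reacts.

**Compound list**
1 | 1-bromo-3,5-dimethoxybenzene | COc1cc(Br)cc(OC)c1 | starting material
2 | 1,7-dibromoheptane | BrCCCCCCCBr | starting material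
3 | (3,5-dimethoxyphenyl)magnesium bromide | COc1cc([Mg]Br)cc(OC)c1 | intermediate
4 | 1-(7-bromoheptyl)-3,5-dimethoxybenzene | COc1cc(CCCCCCCBr)cc(OC)c1 | intermediate
5 | 1,14-bis(3,5-dimethoxyphenyl)tetradecane | COc1cc(CCCCCCCCCCCCCCc2cc(OC)cc(OC)c2)cc(OC)c1 | intermediate
6 | bisnorstriatol, 5,5′-(tetradecane-1,14-diyl)bis(benzene-1,3-diol) | Oc1cc(O)cc(CCCCCCCCCCCCCCc2cc(O)cc(O)c2)c1 | target

**Total step count:** 3
**Longest linear sequence:** 3 steps (1 → 4 → 5 → 6)

**Steps most likely to fail**

Step 2. β-Hydride elimination from the alkylnickel intermediate, or hydrodehalogenation, may consume the bromide faster than the second C–Br activation, so that chain-terminated monomers form instead of the dimer. The fallback forms the same central bond as an alkene by olefin metathesis. It sets out from 1: the Grignard reagent 3 is coupled with 8-bromooct-1-ene (Li2CuCl4 cat., THF, 0 °C) to give 1,3-dimethoxy-5-(oct-7-en-1-yl)benzene F1. Self-metathesis of F1 (Grubbs second-generation catalyst, CH2Cl2, 40 °C, ethene purged) should give (E)-1,14-bis(3,5-dimethoxyphenyl)tetradec-7-ene F2; an E/Z mixture is expected (E isomer written), and both isomers converge in the next operation. Hydrogenation (H2, Pd/C, EtOAc) comes back to the route at 5.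

Step 1. Over-reaction at the second C–Br terminus (double arylation) and oxidative biaryl formation from the Grignard reagent may erode the mono-alkylation. The fallback builds the chain from a terminal alkyne that carries only one reactive end. It sets out from 1: Sonogashira coupling with hept-6-yn-1-ol (Pd(PPh3)2Cl2, CuI, Et3N, 70 °C) should give 7-(3,5-dimethoxyphenyl)hept-6-yn-1-ol F3. Hydrogenation (H2, Pd/C, EtOAc) should give 7-(3,5-dimethoxyphenyl)heptan-1-ol F4. An Appel reaction (CBr4, PPh3, CH2Cl2, 0 °C) comes back to the route at 4.

Step 3. Cleavage of the four methyl ethers may stop part-way and leave mixtures of partially methylated phenols, or the electron-rich rings may be brominated on prolonged exposure to BBr3/HBr. The fallback changes the protecting group to benzyl, so that the last step is a neutral hydrogenolysis. It sets out from 2: 1,3-bis(benzyloxy)-5-bromobenzene F5 is converted to [3,5-bis(benzyloxy)phenyl]magnesium bromide F6 (Mg, THF) and coupled with excess 2 (Li2CuCl4 cat., THF, 0 °C) to give 1,3-bis(benzyloxy)-5-(7-bromoheptyl)benzene F7. The nickel-catalysed reductive homocoupling of step 2 should then give 1,14-bis[3,5-bis(benzyloxy)phenyl]tetradecane F8. Hydrogenolysis (H2, Pd/C, EtOAc/MeOH) comes back to the route at 6.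

**Further compounds**
F1 | step 2 | 1,3-dimethoxy-5-(oct-7-en-1-yl)benzene | COc1cc(CCCCCCC=C)cc(OC)c1
F2 | step 2 | (E)-1,14-bis(3,5-dimethoxyphenyl)tetradec-7-ene | COc1cc(CCCCCC/C=C/CCCCCCc2cc(OC)cc(OC)c2)cc(OC)c1
F3 | step 1 | 7-(3,5-dimethoxyphenyl)hept-6-yn-1-ol | COc1cc(C#CCCCCCO)cc(OC)c1
F4 | step 1 | 7-(3,5-dimethoxyphenyl)heptan-1-ol | COc1cc(CCCCCCCO)cc(OC)c1
F5 | step 3 | 1,3-bis(benzyloxy)-5-bromobenzene | Brc1cc(OCc2ccccc2)cc(OCc2ccccc2)c1
F6 | step 3 | [3,5-bis(benzyloxy)phenyl]magnesium bromide | Br[Mg]c1cc(OCc2ccccc2)cc(OCc2ccccc2)c1
F7 | step 3 | 1,3-bis(benzyloxy)-5-(7-bromoheptyl)benzene | BrCCCCCCCc1cc(OCc2ccccc2)cc(OCc2ccccc2)c1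
F8 | step 3 | 1,14-bis[3,5-bis(benzyloxy)phenyl]tetradecane | c1ccccc1COc1cc(CCCCCCCCCCCCCCc2cc(OCc3ccccc3)cc(OCc3ccccc3)c2)cc(OCc2ccccc2)c1
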